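The target is cut at the ring-fusion bond Ca–Cb (Ca = CH on CMe2; Cb = O–CH on C3 of quinolinone A) and at the aryl ether O4'–C4' of quinolinone B. The feature exploited is that both halves are 4-oxygenated 2-quinolones carrying one carbon on C3 (Cb on A, Cc on B), so one 4-chloro-3-formylquinolinone serves twice, while Ca–CMe2–O4 plus the Cc–CH2CMe2OH chain is a masked δ-lactone. In one operation the lithium enolate of the (R)-4-aryl-6,6-dimethyl-δ-lactone precursor (aryl = 4-chloro-2-quinolon-3-yl, future ring B) adds anti to that aldehyde and the aldolate displaces the 4'-chloride, forming Ca–Cb, both new stereocentres and pyran ring B.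

Key step: step 6

Labels: quinolinone A/ring A is the half fused to the gem-dimethylpyran; quinolinone B/ring B (primed atoms) is the other half; Cc is the CH bearing the CH2CMe2OH chain. The target SMILES reads Ca R, Cb S, Cc R (Ca–H/Cb–H cis, Ca–H/Cc–H trans), and the lactone precursor (Cc R) and the key-step product (Ca R, Cb S, Cc R) agree with it.

Assumption: the alkaloid catalyst named in step 4 is taken to deliver the (3S)-hemiester; should the (3R)-hemiester predominate, the pseudoenantiomeric hydroquinine-derived catalyst (DHQ)2AQN is used instead and nothing else changes.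

Step 1
Reactants: 1 4-hydroxy-1-methylquinolin-2(1H)-one
Product: 2 4-chloro-1-methyl-2-oxo-1,2-dihydroquinoline-3-carbaldehyde
Conditions: POCl3 (4 equiv), DMF, 0 → 60 °C; then ice/aq. NaOAc
Reagents that add atoms: N,N-dimethylformamide CN(C)C=O (formyl carbon); phosphoryl chloride O=P(Cl)(Cl)Cl (chlorine); water O (aldehyde oxygen)
Why: Vilsmeier–Haack chloroformylation, in which the chloroiminium salt formylates the nucleophilic C3 of the enolic quinolinone and the vinylogous-acid hydroxyl is exchanged for chloride in the same pot, the iminium being hydrolysed on work-up; no stereocentre is formed.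

Step 2
Reactants: 2 4-chloro-1-methyl-2-oxo-1,2-dihydroquinoline-3-carbaldehyde; 3 Meldrum's acid (2.1 equiv)
Product: 6 3-(4-chloro-1-methyl-2-oxo-1,2-dihydroquinolin-3-yl)pentanedioic acid, via alkylidene Meldrum's acid 4 (not isolated), via bis-Meldrum's acid adduct 5 (not isolated)
Conditions: ethylenediammonium diacetate (5 mol %), MeCN, rt; then 6 M HCl–dioxane, 90 °C
Reagents that add atoms: Meldrum's acid CC1(C)OC(=O)CC(=O)O1; water O
Why: Knoevenagel condensation to 4 and Michael addition of a second Meldrum's acid give 5, whose acylal rings are hydrolysed and doubly decarboxylated in hot aqueous acid (the standard 3-arylglutaric acid synthesis), the buffered catalyst and the acidic second stage keeping strong nucleophiles away from the 4-chloride; the product is achiral.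

Step 3
Reactants: 6 3-(4-chloro-1-methyl-2-oxo-1,2-dihydroquinolin-3-yl)pentanedioic acid
Product: 7 4-(4-chloro-1-methyl-2-oxo-1,2-dihydroquinolin-3-yl)oxane-2,6-dione (3-arylglutaric anhydride)
Conditions: Ac2O, 100 °C; evaporate, crystallise
Reagents that add atoms: none
Why: Dehydrative cyclisation of a glutaric acid to its six-membered cyclic anhydride through the mixed acetic anhydride; the prochiral anhydride has no stereocentre.

Step 4
Reactants: 7 4-(4-chloro-1-methyl-2-oxo-1,2-dihydroquinolin-3-yl)oxane-2,6-dione
Product: 8 (3S)-3-(4-chloro-1-methyl-2-oxo-1,2-dihydroquinolin-3-yl)-5-methoxy-5-oxopentanoic acid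
Conditions: MeOH (10 equiv), hydroquinidine anthraquinone-1,4-diyl diether (DHQD)2AQN (0.2 equiv), Et2O–THF, −40 °C; dilute HCl wash
Reagents that add atoms: methanol CO
Why: Alkaloid-catalysed desymmetrising alcoholysis of a prochiral 3-substituted glutaric anhydride, in which the chiral tertiary amine acts as general base for methanol and differentiates the two enantiotopic carbonyl groups, so that Cc is set under catalyst control (the hemiester can be upgraded by crystallising an amine salt).

Step 5
Reactants: 8 (3S)-hemiester; 9 methylmagnesium bromide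
Product: 11 (4R)-4-(4-chloro-1-methyl-2-oxo-1,2-dihydroquinolin-3-yl)-6,6-dimethyloxan-2-one, via hydroxy acid 10 (not isolated)
Conditions: MeMgBr (3.5 equiv), THF, −20 → 0 °C; 1 M HCl; then TsOH·H2O (5 mol %), CH2Cl2, rt
Reagents that add atoms: methylmagnesium bromide C[Mg]Br
Why: Grignard double addition to the methyl ester while the carboxylate is protected in situ as its bromomagnesium salt, followed by acid-catalysed lactonisation of δ-hydroxy acid 10; Cc is not touched (the descriptor changes from S to R only because the two arms swap CIP priority).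

Step 6
Reactants: 11 (4R)-lactone; 2 4-chloro-1-methyl-2-oxo-1,2-dihydroquinoline-3-carbaldehyde
Product: 14 tetracyclic chloro lactone (ring B pyrano[3,2-c]quinolin-5-one trans-fused at Ca–Cc to the 6,6-dimethyl δ-lactone; 4-chloro-1-methyl-2-oxoquinolin-3-yl on Cb; Ca R / Cb S / Cc R), via lithium enolate 12 (not isolated), via lithium aldolate 13 (not isolated)
Conditions: LiN(iPr)2 (1.0 equiv; 11 1.05 equiv), THF, −78 °C; 2 (1.0 equiv), −78 °C; then −78 → 0 °C; pH 7 buffer
Reagents that add atoms: none
Why: Deprotonation gives the ring-locked E(O) lithium enolate 12, which adds to the formyl group of 2 through a closed chair (Zimmerman–Traxler) transition state to give anti aldolate 13, whose alkoxide then attacks C4' of quinolinone B by addition–elimination and expels chloride, an irreversible step that removes the aldolate before retro-aldol can scramble it. The closest known reaction types are anti-selective aldol additions of β-substituted δ-lactone lithium enolates and intramolecular SNAr etherifications of 4-chloro-2-quinolones. Pyran ring B (O4'–Cb–Ca–Cc–C3'–C4') closes as a 6-endo-trig oxa-Michael addition–elimination, the attacked C3'=C4' bond lying inside the new ring, whereas attack on the 4-chloride of quinolinone A would need a four-membered ring and does not compete. Ca is controlled by the resident Cc stereocentre, because the aryl group on Cc blocks one enolate face and the aldehyde bonds trans to it (hence the trans fusion of lactone and ring B), and Cb is controlled relative to Ca by the fixed enolate geometry with the aldehyde substituent equatorial in the chair. The step needs 1,2-addition to the aldehyde instead of attack at its C4 (hard lithium enolate at −78 °C), anti and trans diastereoselectivity (enolate geometry and β-aryl group) and absence of excess base, since the product has an acidic Ca–H β to the O4' leaving group; the base is therefore the limiting reagent.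

Step 7
Reactants: 14 tetracyclic chloro lactone; 9 methylmagnesium bromide
Product: 16 (2S,3R,4R)-2-(4-chloro-1-methyl-2-oxo-1,2-dihydroquinolin-3-yl)-3-(2-hydroxypropan-2-yl)-4-(2-hydroxy-2-methylpropyl)-6-methyl-3,4-dihydro-2H-pyrano[3,2-c]quinolin-5(6H)-one, via methyl ketone 15 (not isolated)
Conditions: MeMgBr (4 equiv), anhydrous CeCl3 (4 equiv), THF, −78 → 0 °C; then H2O
Reagents that add atoms: methylmagnesium bromide C[Mg]Br
Why: Organocerium double 1,2-addition to the lactone through ketone 15, in which the weakly basic trivalent cerium reagent adds faster than it deprotonates Ca–H, so that β-elimination of O4' and epimerisation at Ca are avoided, while the vinylogous amide carbonyls of both quinolinones and the aryl chloride are inert; no stereocentre is changed.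

Step 8
Reactants: 16 diol
Product: 18 target CNP0202276.1, via disodium dialkoxide 17 (not isolated)
Conditions: NaH (2.2 equiv), THF–DMF, 0 °C → rt; then H2O
Reagents that add atoms: none
Why: Intramolecular SNAr (addition–elimination at the vinylogous acyl chloride C4 of quinolinone A) by the tertiary alkoxide on the CMe2 group of Ca closes the six-membered gem-dimethylpyran of ring A, the cis arrangement of CMe2O– on Ca and quinolinone A on Cb bringing the partners together, whereas the side-chain alkoxide could only form an eight-membered ring and is recovered as the free alcohol; no stereocentre is touched.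

Compound list
1 | 4-hydroxy-1-methylquinolin-2(1H)-one | Cn1c(=O)cc(O)c2ccccc21 | starting material
2 | 4-chloro-1-methyl-2-oxo-1,2-dihydroquinoline-3-carbaldehyde | Cn1c(=O)c(C=O)c(Cl)c2ccccc21 | intermediate
3 | Meldrum's acid (2,2-dimethyl-1,3-dioxane-4,6-dione) | CC1(C)OC(=O)CC(=O)O1 | starting material
4 | alkylidene Meldrum's acid (not isolated): 5-[(4-chloro-1-methyl-2-oxo-1,2-dihydroquinolin-3-yl)methylidene]-2,2-dimethyl-1,3-dioxane-4,6-dione | CC1(C)OC(=O)C(=Cc2c(Cl)c3ccccc3n(C)c2=O)C(=O)O1 | intermediate
5 | bis-Meldrum's acid adduct (not isolated): 5,5'-[(4-chloro-1-methyl-2-oxo-1,2-dihydroquinolin-3-yl)methylene]bis(2,2-dimethyl-1,3-dioxane-4,6-dione) | CC1(C)OC(=O)C(C(c2c(Cl)c3ccccc3n(C)c2=O)C2C(=O)OC(C)(C)OC2=O)C(=O)O1 | intermediate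
6 | 3-(4-chloro-1-methyl-2-oxo-1,2-dihydroquinolin-3-yl)pentanedioic acid | OC(=O)CC(CC(=O)O)c1c(Cl)c2ccccc2n(C)c1=O | intermediate
7 | 4-(4-chloro-1-methyl-2-oxo-1,2-dihydroquinolin-3-yl)oxane-2,6-dione | O=C1CC(CC(=O)O1)c1c(Cl)c2ccccc2n(C)c1=O | intermediate
8 | (3S)-3-(4-chloro-1-methyl-2-oxo-1,2-dihydroquinolin-3-yl)-5-methoxy-5-oxopentanoic acid | COC(=O)C[C@@H](c1c(Cl)c2ccccc2n(C)c1=O)CC(=O)O | intermediate
9 | methylmagnesium bromide | C[Mg]Br | starting material
10 | hydroxy acid (not isolated): (3R)-3-(4-chloro-1-methyl-2-oxo-1,2-dihydroquinolin-3-yl)-5-hydroxy-5-methylhexanoic acid | CC(C)(O)C[C@@H](c1c(Cl)c2ccccc2n(C)c1=O)CC(=O)O | intermediate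
11 | (4R)-4-(4-chloro-1-methyl-2-oxo-1,2-dihydroquinolin-3-yl)-6,6-dimethyloxan-2-one | CC1(C)C[C@@H](c2c(Cl)c3ccccc3n(C)c2=O)CC(=O)O1 | intermediate
12 | lithium enolate (not isolated): lithium (4R)-4-(4-chloro-1-methyl-2-oxo-1,2-dihydroquinolin-3-yl)-6,6-dimethyl-5,6-dihydro-4H-pyran-2-olate | [Li+].[O-]C1=C[C@H](c2c(Cl)c3ccccc3n(C)c2=O)CC(C)(C)O1 | intermediate
13 | lithium aldolate, anti (not isolated): lithium (S)-(4-chloro-1-methyl-2-oxo-1,2-dihydroquinolin-3-yl)[(3R,4R)-4-(4-chloro-1-methyl-2-oxo-1,2-dihydroquinolin-3-yl)-6,6-dimethyl-2-oxooxan-3-yl]methanolate | O=C1OC(C)(C)C[C@@H](c2c(Cl)c3ccccc3n(C)c2=O)[C@@H]1[C@H]([O-])c1c(Cl)c2ccccc2n(C)c1=O.[Li+] | intermediate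
14 | tetracyclic chloro lactone: ring B (6-methyl-pyrano[3,2-c]quinolin-5-one) trans-fused at Ca–Cc to the 6,6-dimethyl δ-lactone (C=O on Ca, CH2CMe2O on Cc), Cb bearing 4-chloro-1-methyl-2-oxo-1,2-dihydroquinolin-3-yl cis to the lactone carbonyl; Ca R, Cb S, Cc R | O=C1OC(C)(C)C[C@H]2c3c(c4ccccc4n(C)c3=O)O[C@H](c3c(Cl)c4ccccc4n(C)c3=O)[C@H]12 | intermediate
15 | methyl ketone (not isolated; as its alkoxide in the flask): (2S,3R,4R)-3-acetyl-2-(4-chloro-1-methyl-2-oxo-1,2-dihydroquinolin-3-yl)-4-(2-hydroxy-2-methylpropyl)-6-methyl-3,4-dihydro-2H-pyrano[3,2-c]quinolin-5(6H)-one | CC(C)(O)C[C@H]1c2c(c3ccccc3n(C)c2=O)O[C@H](c2c(Cl)c3ccccc3n(C)c2=O)[C@@H]1C(C)=O | intermediate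
16 | (2S,3R,4R)-2-(4-chloro-1-methyl-2-oxo-1,2-dihydroquinolin-3-yl)-3-(2-hydroxypropan-2-yl)-4-(2-hydroxy-2-methylpropyl)-6-methyl-3,4-dihydro-2H-pyrano[3,2-c]quinolin-5(6H)-one | CC(C)(O)C[C@H]1c2c(c3ccccc3n(C)c2=O)O[C@H](c2c(Cl)c3ccccc3n(C)c2=O)[C@@H]1C(C)(C)O | intermediate
17 | disodium dialkoxide of 16 (not isolated) | [Na+].[Na+].CC(C)([O-])C[C@H]1c2c(c3ccccc3n(C)c2=O)O[C@H](c2c(Cl)c3ccccc3n(C)c2=O)[C@@H]1C(C)(C)[O-] | intermediate
18 | CNP0202276.1: two 6-methyl-pyrano[3,2-c]quinolin-5-ones whose pyran rings share the Ca–Cb bond (cis fusion), gem-dimethyl on the ring A pyran, 2-hydroxy-2-methylpropyl on Cc trans to the Ca substituent; Ca R, Cb S, Cc R | Cn1c(=O)c2c(c3ccccc31)OC(C)(C)[C@H]1[C@@H]2Oc2c(c(=O)n(C)c3ccccc23)[C@@H]1CC(C)(C)O | target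

Total step count: 8. Longest linear sequence: 8 steps (1 → 2 → 6 → 7 → 8 → 11 → 14 → 16 → 18); aldehyde 2 enters twice, in steps 2 and 6.

Steps most likely to fail

Step 6. The anti (Ca–Cb) selectivity may erode through retro-aldol equilibration if the chloride displacement from the lithium alkoxide is slow, and any surplus base may open ring B by β-elimination of O4'. The fallback separates the two events, setting out from 11 and returning at 14. Lactone 11 would be converted (LiN(iPr)2, Me3SiCl, THF, −78 °C) into the trimethylsilyl ketene acetal F1. A BF3·OEt2-mediated Mukaiyama aldol addition of F1 to aldehyde 2 in CH2Cl2 at −78 °C runs through an open transition state under non-basic conditions, where the adduct is held as a silyl ether and cannot revert. After aqueous work-up it should give the β-hydroxy lactone F2, with Ca again bonded trans to the aryl group and any Cb epimer removed by chromatography at this neutral stage. Cs2CO3 in MeCN at rt would then close ring B by the same intramolecular chloride displacement, with only a low stationary concentration of alkoxide, to give 14.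

Step 7. Deprotonation at Ca may compete with carbonyl addition and lead to β-elimination that opens ring B, or the addition may stop after the first methyl group at the hemiketal stage because the carbonyl is hindered. The fallback introduces the two methyl groups one at a time with reagents of low basicity, setting out from 14 and returning at 16. Aminolysis of lactone 14 with MeNH(OMe)·HCl/AlMe3 in CH2Cl2 should give the hydroxy Weinreb amide F3. One equivalent of methyl nucleophile (MeMgBr–CeCl3, THF, −78 °C) adds to F3 to give a stable chelate, so the methyl ketone 15 (already in the compound list, here isolated) is released only on work-up. Methyltitanium triisopropoxide, MeTi(OiPr)3, in THF at 0 °C → rt, a non-basic reagent that adds to enolisable ketones without deprotonation, would then deliver the second methyl group to give 16.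

Step 2. The activated 4-chloride may be displaced (by the enolate oxygen of Meldrum's acid, by the amine catalyst, or by a carboxyl group in the hot acid stage) in competition with the two C–C bond formations. The fallback builds the glutarate under Lewis-acidic conditions without free enolates, setting out from 2 and returning at 6. A TiCl4/pyridine-mediated Knoevenagel condensation of 2 with dimethyl malonate (THF, 0 °C) should give the alkylidene malonate F4. A TiCl4-promoted Mukaiyama–Michael addition of 1-methoxy-1-(trimethylsilyloxy)ethene to F4 (CH2Cl2, −78 °C) would give the triester F5. Hydrolysis and decarboxylation of F5 in 6 M HCl–AcOH at 90 °C would give diacid 6.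

Further compounds
F1 | step 6 | trimethylsilyl ketene acetal: (4R)-4-(4-chloro-1-methyl-2-oxo-1,2-dihydroquinolin-3-yl)-6,6-dimethyl-2-(trimethylsilyloxy)-5,6-dihydro-4H-pyran | C[Si](C)(C)OC1=C[C@H](c2c(Cl)c3ccccc3n(C)c2=O)CC(C)(C)O1
F2 | step 6 | β-hydroxy lactone (anti aldol): (3R,4R)-4-(4-chloro-1-methyl-2-oxo-1,2-dihydroquinolin-3-yl)-3-[(S)-(4-chloro-1-methyl-2-oxo-1,2-dihydroquinolin-3-yl)(hydroxy)methyl]-6,6-dimethyloxan-2-one | O=C1OC(C)(C)C[C@@H](c2c(Cl)c3ccccc3n(C)c2=O)[C@@H]1[C@H](O)c1c(Cl)c2ccccc2n(C)c1=O
F3 | step 7 | hydroxy Weinreb amide: (2S,3R,4R)-2-(4-chloro-1-methyl-2-oxo-1,2-dihydroquinolin-3-yl)-4-(2-hydroxy-2-methylpropyl)-N-methoxy-N,6-dimethyl-5-oxo-3,4,5,6-tetrahydro-2H-pyrano[3,2-c]quinoline-3-carboxamide | CC(C)(O)C[C@H]1c2c(c3ccccc3n(C)c2=O)O[C@H](c2c(Cl)c3ccccc3n(C)c2=O)[C@@H]1C(=O)N(C)OC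
F4 | step 2 | dimethyl 2-[(4-chloro-1-methyl-2-oxo-1,2-dihydroquinolin-3-yl)methylidene]propanedioate | COC(=O)C(=Cc1c(Cl)c2ccccc2n(C)c1=O)C(=O)OC
F5 | step 2 | trimethyl 2-(4-chloro-1-methyl-2-oxo-1,2-dihydroquinolin-3-yl)propane-1,1,3-tricarboxylate | COC(=O)CC(c1c(Cl)c2ccccc2n(C)c1=O)C(C(=O)OC)C(=O)OC
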